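Rings A and B are disconnected together: ring A at C1–C2 and ring B at C9–C10 (labdane numbering). The route exploits the 1,3-relationship between the oxygenated C2 and the quaternary ring-fusion carbon C10: when the CH2 terminus (C1) of an isopropenyl group attacks a C2 aldehyde, ring A closes and a tertiary cation appears exactly at C10; capture by the C8=C9 alkene closes ring B, and proton loss installs the C7=C8 alkene. One operation thus turns an acyclic, farnesoate-derived trienal with a single stereocentre (C5, from an enantioselective allyl–allyl coupling) into the trans-decalin with C9 and C10 set; oxidation and reduction then fix the axial C2 oxygen.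

Key step: step 5

Remark: ring atoms carry labdane numbers (C1 to C10, methyls C17 to C20, side chain C11 to C16), the target being (2S,5R,9R,10R,13E); the (S)-configured diphosphine in step 3 is assumed to give the (10S)-diene 5, and its antipode is used if the sense of induction proves opposite.

Step 1
Reactants: 1 methyl (2E,6E)-farnesoate
Product: 2 methyl (2E,6E,10E)-12-hydroxy-3,7,11-trimethyldodeca-2,6,10-trienoate
Conditions: SeO2 (cat.), t-BuOOH, salicylic acid (cat.), CH2Cl2, 0 °C to rt
Reagents that add atoms: selenium dioxide, O=[Se]=O (catalytic oxygen carrier); tert-butyl hydroperoxide, CC(C)(C)OO (terminal oxidant)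
Why: Sharpless allylic oxidation (ene reaction then [2,3]-sigmatropic shift) should attack the most electron-rich, terminal trisubstituted alkene at its E-methyl group and give the E allylic alcohol, the internal and the ester-conjugated alkenes being less reactive.

Step 2
Reactants: 2 methyl (2E,6E,10E)-12-hydroxy-3,7,11-trimethyldodeca-2,6,10-trienoate
Product: 3 methyl (2E,6E,10E)-12-chloro-3,7,11-trimethyldodeca-2,6,10-trienoate
Conditions: PPh3, CCl4, reflux
Reagents that add atoms: carbon tetrachloride, ClC(Cl)(Cl)Cl
Why: Appel chlorination should replace the primary allylic hydroxyl by SN2 displacement without allylic transposition or loss of alkene geometry, the enoate being inert.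

Step 3
Reactants: 3 methyl (2E,6E,10E)-12-chloro-3,7,11-trimethyldodeca-2,6,10-trienoate; 4 prenylboronic acid pinacol ester
Product: 5 methyl (2E,6E,10S)-3,7,11,11-tetramethyl-10-(prop-1-en-2-yl)trideca-2,6,12-trienoate
Conditions: Pd2(dba)3 (2.5 mol %, zerovalent palladium), (S)-MeO-furyl-BIPHEP [(S)-2,2′-bis(di-2-furylphosphino)-6,6′-dimethoxy-1,1′-biphenyl, 6 mol %], CsF, THF, 60 °C
Reagents that add atoms: none
Why: Palladium-catalysed enantioselective branch-selective allyl–allyl cross-coupling should proceed by 3,3′-reductive elimination from the bis(η1-allyl)palladium intermediate, joining the two substituted allyl termini to form the C4–C5 bond (tertiary carbon next to the gem-dimethyl quaternary carbon), converting the C10=C5 alkene into the isopropenyl group and setting the C5 stereocentre (C10 of 5, S) under control of the chiral diphosphine.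

Step 4
Reactants: 5 methyl (2E,6E,10S)-3,7,11,11-tetramethyl-10-(prop-1-en-2-yl)trideca-2,6,12-trienoate
Product: 6 methyl (2E,6E,10S)-3,7,11,11-tetramethyl-13-oxo-10-(prop-1-en-2-yl)trideca-2,6-dienoate
Conditions: PdCl2(PhCN)2 (cat.), CuCl2·2H2O (cat.), AgNO2 (cat.), O2 (1 atm), t-BuOH/MeNO2, rt
Reagents that add atoms: dioxygen, O=O (delivered through the nitrite co-catalyst)
Why: The nitrite-modified aldehyde-selective Wacker oxidation should act only on the monosubstituted vinyl group (1,1-disubstituted and trisubstituted alkenes are inert), the adjacent quaternary carbon reinforcing anti-Markovnikov oxygenation to give the C2 aldehyde without touching the C5 stereocentre.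

Step 5
Reactants: 6 methyl (2E,6E,10S)-3,7,11,11-tetramethyl-13-oxo-10-(prop-1-en-2-yl)trideca-2,6-dienoate
Product: 8 methyl (2E)-5-[(1R,4aR,7R,8aR)-7-hydroxy-2,5,5,8a-tetramethyl-1,4,4a,5,6,7,8,8a-octahydronaphthalen-1-yl]-3-methylpent-2-enoate, via monocyclic C10 carbocation 7 (not isolated)
Conditions: MeAlCl2 (3 equiv), CH2Cl2, −78 to −20 °C; then 1 M HCl
Reagents that add atoms: none
Why: MeAlCl2 activates the C2 aldehyde, the CH2 terminus (C1) of the isopropenyl group attacks it (Prins addition) to close ring A and leave the tertiary cation 7 at C10, which is captured by C9 of the (E)-C8=C9 alkene to close ring B; loss of H-7 from the resulting C8 cation gives the C7=C8 alkene, the proton being consumed by an Al–CH3 bond. The closest known reaction type is the alkylaluminium-halide-promoted carbonyl-ene/cation–olefin cyclisation of unsaturated aldehydes (aldehyde-initiated polyene cyclisation). Ring A closes 6-exo with respect to the carbonyl and 6-endo-trig with respect to the C1=C10 alkene, ring B closes 6-endo-trig at C8=C9, both through chair transition states. C10 and C9 are controlled by the existing C5 stereocentre: with the C6 chain equatorial on the ring-A chair the C9–C10 bond should form equatorially (the axial face of C10 is shielded by the axial C4 methyl), giving the trans-decalin with axial C10 methyl, and the E alkene geometry places C11 equatorial at C9; C2 is set by the chair with the aluminated oxygen equatorial, and either C2 epimer is corrected in steps 6 and 7. The step needs bicyclisation to outrun the 1,5-hydrogen shift of the simple ene pathway and needs termination after ring B: excess strong Lewis acid favours the open zwitterion, the C8=C9 alkene is held in reach of C10 by the three-carbon tether from C5, and the ester-conjugated C13=C14 alkene is too electron-poor to add to the C8 cation.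

Step 6
Reactants: 8 methyl (2E)-5-[(1R,4aR,7R,8aR)-7-hydroxy-2,5,5,8a-tetramethyl-1,4,4a,5,6,7,8,8a-octahydronaphthalen-1-yl]-3-methylpent-2-enoate
Product: 9 methyl (2E)-3-methyl-5-[(1R,4aR,8aR)-2,5,5,8a-tetramethyl-7-oxo-1,4,4a,5,6,7,8,8a-octahydronaphthalen-1-yl]pent-2-enoate
Conditions: Dess–Martin periodinane, CH2Cl2, rt
Reagents that add atoms: none
Why: Dess–Martin oxidation should convert the C2 carbinol (either epimer) into the ketone under neutral conditions that leave the alkenes, the ester and the ring stereocentres untouched.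

Step 7
Reactants: 9 methyl (2E)-3-methyl-5-[(1R,4aR,8aR)-2,5,5,8a-tetramethyl-7-oxo-1,4,4a,5,6,7,8,8a-octahydronaphthalen-1-yl]pent-2-enoate
Product: 10 (2E)-5-[(1R,4aR,7S,8aR)-7-hydroxy-2,5,5,8a-tetramethyl-1,4,4a,5,6,7,8,8a-octahydronaphthalen-1-yl]-3-methylpent-2-en-1-ol
Conditions: i-Bu2AlH (5 equiv), CH2Cl2, −78 to 0 °C; aq. potassium sodium tartrate
Reagents that add atoms: none
Why: Hydride reduction with i-Bu2AlH should reduce the enoate to the allylic alcohol (1,2-reduction) and the C2 ketone from its equatorial face, because the axial face is shielded by the two syn-axial methyl groups on C4 and C10, so that the new C2 stereocentre carries the axial hydroxyl cis to the C10 methyl (2S).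

Step 8
Reactants: 10 (2E)-5-[(1R,4aR,7S,8aR)-7-hydroxy-2,5,5,8a-tetramethyl-1,4,4a,5,6,7,8,8a-octahydronaphthalen-1-yl]-3-methylpent-2-en-1-ol
Product: 11 (2E)-5-[(1R,4aR,7S,8aR)-7-acetoxy-2,5,5,8a-tetramethyl-1,4,4a,5,6,7,8,8a-octahydronaphthalen-1-yl]-3-methylpent-2-en-1-yl acetate
Conditions: Ac2O, pyridine, DMAP (cat.), rt to 40 °C
Reagents that add atoms: acetic anhydride, CC(=O)OC(C)=O
Why: DMAP-catalysed acylation should esterify both the primary allylic and the hindered axial secondary hydroxyl without affecting any stereocentre.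

Compound list

1 | methyl (2E,6E)-farnesoate [methyl (2E,6E)-3,7,11-trimethyldodeca-2,6,10-trienoate] | CC(C)=CCC/C(C)=C/CC/C(C)=C/C(=O)OC | starting material
2 | methyl (2E,6E,10E)-12-hydroxy-3,7,11-trimethyldodeca-2,6,10-trienoate | OC/C(C)=C/CC/C(C)=C/CC/C(C)=C/C(=O)OC | intermediate
3 | methyl (2E,6E,10E)-12-chloro-3,7,11-trimethyldodeca-2,6,10-trienoate | ClC/C(C)=C/CC/C(C)=C/CC/C(C)=C/C(=O)OC | intermediate
4 | prenylboronic acid pinacol ester [4,4,5,5-tetramethyl-2-(3-methylbut-2-en-1-yl)-1,3,2-dioxaborolane] | CC(C)=CCB1OC(C)(C)C(C)(C)O1 | starting material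
5 | methyl (2E,6E,10S)-3,7,11,11-tetramethyl-10-(prop-1-en-2-yl)trideca-2,6,12-trienoate | C=CC(C)(C)[C@H](C(C)=C)CC/C(C)=C/CC/C(C)=C/C(=O)OC | intermediate
6 | methyl (2E,6E,10S)-3,7,11,11-tetramethyl-13-oxo-10-(prop-1-en-2-yl)trideca-2,6-dienoate | O=CCC(C)(C)[C@H](C(C)=C)CC/C(C)=C/CC/C(C)=C/C(=O)OC | intermediate
7 | monocyclic C10 carbocation: ring A closed, C2 oxygen bound as the MeAlCl2 aluminate, acyclic (E,E)-dienoate chain on C5 | COC(=O)/C=C(\C)CC/C=C(\C)CC[C@H]1[C+](C)C[C@H](O[Al-](C)(Cl)Cl)CC1(C)C | intermediate
8 | methyl (2E)-5-[(1R,4aR,7R,8aR)-7-hydroxy-2,5,5,8a-tetramethyl-1,4,4a,5,6,7,8,8a-octahydronaphthalen-1-yl]-3-methylpent-2-enoate (labdane numbering 2R,5R,9R,10R; 2-OH equatorial) | COC(=O)/C=C(\C)CC[C@@H]1C(C)=CC[C@@H]2C(C)(C)C[C@@H](O)C[C@@]12C | intermediate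
9 | methyl (2E)-3-methyl-5-[(1R,4aR,8aR)-2,5,5,8a-tetramethyl-7-oxo-1,4,4a,5,6,7,8,8a-octahydronaphthalen-1-yl]pent-2-enoate | COC(=O)/C=C(\C)CC[C@@H]1C(C)=CC[C@@H]2C(C)(C)CC(=O)C[C@@]12C | intermediate
10 | (2E)-5-[(1R,4aR,7S,8aR)-7-hydroxy-2,5,5,8a-tetramethyl-1,4,4a,5,6,7,8,8a-octahydronaphthalen-1-yl]-3-methylpent-2-en-1-ol (2-OH axial, cis to the C10 methyl) | OC/C=C(\C)CC[C@@H]1C(C)=CC[C@@H]2C(C)(C)C[C@H](O)C[C@@]12C | intermediate
11 | (2E)-5-[(1R,4aR,7S,8aR)-7-acetoxy-2,5,5,8a-tetramethyl-1,4,4a,5,6,7,8,8a-octahydronaphthalen-1-yl]-3-methylpent-2-en-1-yl acetate [(2S,5R,9R,10R,13E)-labda-7,13-diene-2,15-diyl diacetate] | CC(=O)OC/C=C(\C)CC[C@@H]1C(C)=CC[C@@H]2C(C)(C)C[C@H](OC(C)=O)C[C@@]12C | target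

Total step count: 8
Longest linear sequence: 8 steps (1 to 11)

Steps most likely to fail

Step 5. The cascade may stop after ring A by 1,5-hydrogen transfer (ene pathway). The C8 cation may be captured by chloride or may lose the wrong proton, giving the exocyclic or tetrasubstituted alkene. Axial attack at C10 would give the cis-fused ring system. The fallback sets out from 6 and separates the two ring closures. Me2AlCl (1.5 equiv, CH2Cl2, −78 °C) should run only the type 2 carbonyl-ene closure of ring A, giving methyl (2E,6E)-9-[(1R,4R)-4-hydroxy-2,2-dimethyl-6-methylidenecyclohexyl]-3,7-dimethylnona-2,6-dienoate F1. Markovnikov protonation of its exocyclic alkene (SnCl4, CH2Cl2, −78 °C, the free hydroxyl serving as Lewis-acid-assisted proton source) regenerates the C10 cation under conditions where no ene pathway exists. Ring B then closes and the route is rejoined at 8.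

Step 3. Transmetallation and reductive elimination at the congested termini may be slow. That would allow linear coupling, β-hydride elimination of the allylpalladium species to a diene, or poor facial discrimination with the 2-methyl-substituted electrophile. The fallback sets out from 2 and builds the C4–C5 bond by a sigmatropic route. Acylation (isobutyric anhydride, DMAP, pyridine) gives the isobutyrate ester F2. Enantioselective Ireland–Claisen rearrangement then follows, through the chiral boron ketene acetal formed with the bromoborane from 1,2-diphenylethane-1,2-diamine bis(3,5-bis(trifluoromethyl)benzenesulfonamide) and Et3N (toluene/hexane, −78 to −20 °C). It gives (3S,6E,10E)-12-methoxy-2,2,6,10-tetramethyl-12-oxo-3-(prop-1-en-2-yl)dodeca-6,10-dienoic acid F3. Mixed-anhydride activation (ClCO2Et, Et3N) and NaBH4 reduce the acid selectively to the neopentyl alcohol F4. Dess–Martin oxidation gives the neopentyl aldehyde F5. Wittig homologation with Ph3P=CHOMe gives the methyl enol ether F6. Mild aqueous acid (HCl, THF) hydrolyses it, and the route is rejoined at 6.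

Step 4. Turnover at the hindered vinyl group may be sluggish. Markovnikov attack would give the methyl ketone, and palladium-mediated isomerisation of the isopropenyl group is possible. The fallback sets out from 5. Hydroboration with disiamylborane (THF, 0 °C) discriminates the monosubstituted vinyl group from the more hindered alkenes. Oxidation with NaBO3·4H2O gives the primary alcohol F7. Dess–Martin oxidation rejoins the route at 6.

Further compounds

F1 | step 5 | methyl (2E,6E)-9-[(1R,4R)-4-hydroxy-2,2-dimethyl-6-methylidenecyclohexyl]-3,7-dimethylnona-2,6-dienoate | COC(=O)/C=C(\C)CC/C=C(\C)CC[C@H]1C(=C)C[C@H](O)CC1(C)C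
F2 | step 3 | methyl (2E,6E,10E)-3,7,11-trimethyl-12-(2-methylpropanoyloxy)dodeca-2,6,10-trienoate | CC(C)C(=O)OC/C(C)=C/CC/C(C)=C/CC/C(C)=C/C(=O)OC
F3 | step 3 | (3S,6E,10E)-12-methoxy-2,2,6,10-tetramethyl-12-oxo-3-(prop-1-en-2-yl)dodeca-6,10-dienoic acid | OC(=O)C(C)(C)[C@H](C(C)=C)CC/C(C)=C/CC/C(C)=C/C(=O)OC
F4 | step 3 | methyl (2E,6E,10S)-12-hydroxy-3,7,11,11-tetramethyl-10-(prop-1-en-2-yl)dodeca-2,6-dienoate | OCC(C)(C)[C@H](C(C)=C)CC/C(C)=C/CC/C(C)=C/C(=O)OC
F5 | step 3 | methyl (2E,6E,10S)-3,7,11,11-tetramethyl-12-oxo-10-(prop-1-en-2-yl)dodeca-2,6-dienoate | O=CC(C)(C)[C@H](C(C)=C)CC/C(C)=C/CC/C(C)=C/C(=O)OC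
F6 | step 3 | methyl (2E,6E,10S)-13-methoxy-3,7,11,11-tetramethyl-10-(prop-1-en-2-yl)trideca-2,6,12-trienoate (enol ether as E/Z mixture) | COC=CC(C)(C)[C@H](C(C)=C)CC/C(C)=C/CC/C(C)=C/C(=O)OC
F7 | step 4 | methyl (2E,6E,10S)-13-hydroxy-3,7,11,11-tetramethyl-10-(prop-1-en-2-yl)trideca-2,6-dienoate | OCCC(C)(C)[C@H](C(C)=C)CC/C(C)=C/CC/C(C)=C/C(=O)OC
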